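**Retrosynthetic overview**
1. The arene is bought. The oxirane is the only ring made and is closed last, by cyclodehydration of an (R) tertiary/primary 1,2-diol without breaking the C–O bond at the stereocentre.
2. The CH2OH of that diol is a masked (E)-propenyl group, revealed by ozonolysis and reduction of a tertiary allylic alcohol.
3. Key disconnection: the tertiary benzylic C–O bond, made by a [2,3]-sigmatropic selenoxide-to-selenenate shift of a (Z)-allylic selenide with 1,3-chirality transfer.
4. The C–Se centre comes by SN2 inversion from the carbinol of (R)-but-3-yn-2-ol, the only chiral material bought.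
5. The Z-trisubstituted alkene comes from syn-hydroarylation of (R)-pent-2-yne-1,4-diol with 5-formyl-2-iodophenyl isovalerate. Both esters come from isovaleryl chloride.

Assumption: 1 (sold in both enantiomeric forms), 4 and 5 are taken as catalogue compounds.

**Step 1**
Reactants: 1 (R)-but-3-yn-2-ol
Product: 3 (R)-pent-2-yne-1,4-diol, via dilithiated butynol 2 (not isolated)
Conditions: n-BuLi (2.1 equiv), THF, -78 °C; (CH2O)n, -78 °C to rt; H2O
Reagents that add atoms: paraformaldehyde (reacts as formaldehyde) C=O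
Why: The lithium acetylide of the O,C-dianion adds to formaldehyde (alkynylation), and no bond at the carbinol carbon is touched, so the bought (R) centre is carried over.

**Step 2**
Reactants: 4 3-hydroxy-4-iodobenzaldehyde; 5 3-methylbutanoyl chloride (isovaleryl chloride)
Product: 6 5-formyl-2-iodophenyl 3-methylbutanoate
Conditions: Et3N, DMAP (cat.), CH2Cl2, 0 °C
Reagents that add atoms: none
Why: This is a DMAP-catalysed O-acylation of the phenol, in which the aldehyde and the aryl iodide are inert and no stereocentre is involved.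

**Step 3**
Reactants: 3 (R)-pent-2-yne-1,4-diol; 6 5-formyl-2-iodophenyl 3-methylbutanoate
Product: 7 5-formyl-2-[(2Z,4R)-1,4-dihydroxypent-2-en-2-yl]phenyl 3-methylbutanoate
Conditions: Pd(OAc)2(PPh3)2 (5 mol %), HCO2H, Et3N, MeCN, 50 °C
Reagents that add atoms: none
Why: In this Cacchi reductive Heck hydroarylation ArPdI adds syn across the alkyne, with aryl on the less hindered carbon next to CH2OH and Pd next to the branched carbinol, and formate replaces Pd by H with retention, which fixes the Z alkene (CH2OH cis to C4) and leaves the (R) centre alone; free allylic OH groups, unlike allylic esters, are not ionised by Pd(0)/formate.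

**Step 4**
Reactants: 7 5-formyl-2-[(2Z,4R)-1,4-dihydroxypent-2-en-2-yl]phenyl 3-methylbutanoate; 5 3-methylbutanoyl chloride
Product: 8 (2Z,4R)-2-[4-formyl-2-(3-methylbutanoyloxy)phenyl]-4-hydroxypent-2-en-1-yl 3-methylbutanoate
Conditions: 5 (1.0 equiv), 2,4,6-collidine, CH2Cl2, -78 to -40 °C
Reagents that add atoms: none
Why: Kinetically controlled acylation with one equivalent of acid chloride at low temperature takes the unhindered primary allylic OH over the secondary OH, and the alkene and the stereocentre are untouched.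

**Step 5 (key step)**
Reactants: 8 (2Z,4R)-2-[4-formyl-2-(3-methylbutanoyloxy)phenyl]-4-hydroxypent-2-en-1-yl 3-methylbutanoate
Product: 12 (2S,3E)-2-[4-formyl-2-(3-methylbutanoyloxy)phenyl]-2-hydroxypent-3-en-1-yl 3-methylbutanoate, via allylic selenide 9 (not isolated), via allylic selenoxide 10 (not isolated), via allylic selenenate 11 (not isolated)
Conditions: N-(phenylselanyl)phthalimide (1.3 equiv), PBu3 (1.3 equiv), THF, -20 to 0 °C, dark; then pyridine, 30 % aq H2O2, 0 °C, 30 min
Reagents that add atoms: hydrogen peroxide OO (the new carbinol O); N-(phenylselanyl)phthalimide O=C1c2ccccc2C(=O)N1[Se]c1ccccc1 (its PhSe group sits only in 9-11)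
Why: PhSe- displaces the oxyphosphonium salt of the alcohol by SN2 with inversion (4R to 4S), and after oxidation the selenoxide-selenenate [2,3]-sigmatropic rearrangement runs below 0 °C with A(1,3) strain against the cis CH2O group holding C4–H in the alkene plane, so oxygen is delivered suprafacially to the face of C2 that carried selenium, which sets the tertiary (2S) C–O centre and the E-propenyl group by 1,3-chirality transfer from the bought centre, and hydrolysis of Se–O then frees the alcohol.

**Step 6**
Reactants: 12 (2S,3E)-2-[4-formyl-2-(3-methylbutanoyloxy)phenyl]-2-hydroxypent-3-en-1-yl 3-methylbutanoate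
Product: 15 (2R)-2-[4-formyl-2-(3-methylbutanoyloxy)phenyl]-2,3-dihydroxypropyl 3-methylbutanoate, via secondary ozonide 13 (not isolated), via hydroxy dialdehyde 14 (not isolated)
Conditions: O3, CH2Cl2, -78 °C (Sudan III end point); Me2S, to rt, evaporate; NaBH(OAc)3 (1.2 equiv), MeCN/AcOH, -20 °C
Reagents that add atoms: ozone [O-][O+]=O
Why: Criegee ozonolysis cuts the only C=C bond, and a hydroxy-directed triacetoxyborohydride reduction (Saksena-Evans type) then passes hydride from boron bound to the tertiary OH to the neighbouring aliphatic CHO, while the aromatic aldehyde reacts only slowly with this weak hydride at -20 °C and the acidic medium holds back acyl migration; no bond at the stereocentre changes, and S to R is only a change in CIP ranking.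

**Step 7**
Reactants: 15 (2R)-2-[4-formyl-2-(3-methylbutanoyloxy)phenyl]-2,3-dihydroxypropyl 3-methylbutanoate
Product: 16 [(2R)-2-[4-formyl-2-(3-methylbutanoyloxy)phenyl]oxiran-2-yl]methyl 3-methylbutanoate (target)
Conditions: PPh3, DIAD, toluene, 0 °C to rt
Reagents that add atoms: none
Why: In this Mitsunobu cyclodehydration only the primary OH forms the oxyphosphonium salt and the tertiary oxygen displaces it in a 3-exo-tet SN2 at CH2, so the C–O bond at the stereocentre is kept (retention, R) and the neutral medium spares both esters and the aldehyde.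

**Compound list**
1 | (R)-but-3-yn-2-ol | C[C@@H](O)C#C | starting material
2 | dilithium salt of (R)-but-3-yn-2-ol (O,C-dianion) | C[C@@H]([O-])C#[C-].[Li+].[Li+] | intermediate (not isolated)
3 | (R)-pent-2-yne-1,4-diol | C[C@@H](O)C#CCO | intermediate
4 | 3-hydroxy-4-iodobenzaldehyde | O=Cc1ccc(I)c(O)c1 | starting material
5 | 3-methylbutanoyl chloride | CC(C)CC(=O)Cl | starting material
6 | 5-formyl-2-iodophenyl 3-methylbutanoate | CC(C)CC(=O)Oc1cc(C=O)ccc1I | intermediate
7 | 5-formyl-2-[(2Z,4R)-1,4-dihydroxypent-2-en-2-yl]phenyl 3-methylbutanoate | C[C@@H](O)/C=C(\CO)c1ccc(C=O)cc1OC(=O)CC(C)C | intermediate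
8 | (2Z,4R)-2-[4-formyl-2-(3-methylbutanoyloxy)phenyl]-4-hydroxypent-2-en-1-yl 3-methylbutanoate | C[C@@H](O)/C=C(\COC(=O)CC(C)C)c1ccc(C=O)cc1OC(=O)CC(C)C | intermediate
9 | (2Z,4S)-2-[4-formyl-2-(3-methylbutanoyloxy)phenyl]-4-(phenylselanyl)pent-2-en-1-yl 3-methylbutanoate | C[C@H]([Se]c1ccccc1)/C=C(\COC(=O)CC(C)C)c1ccc(C=O)cc1OC(=O)CC(C)C | intermediate (not isolated)
10 | (2Z,4S)-2-[4-formyl-2-(3-methylbutanoyloxy)phenyl]-4-(phenylseleninyl)pent-2-en-1-yl 3-methylbutanoate (both configurations at Se) | C[C@H]([Se](=O)c1ccccc1)/C=C(\COC(=O)CC(C)C)c1ccc(C=O)cc1OC(=O)CC(C)C | intermediate (not isolated)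
11 | (2S,3E)-2-[4-formyl-2-(3-methylbutanoyloxy)phenyl]-2-[(phenylselanyl)oxy]pent-3-en-1-yl 3-methylbutanoate | CC(C)CC(=O)OC[C@@](O[Se]c1ccccc1)(c1ccc(C=O)cc1OC(=O)CC(C)C)/C=C/C | intermediate (not isolated)
12 | (2S,3E)-2-[4-formyl-2-(3-methylbutanoyloxy)phenyl]-2-hydroxypent-3-en-1-yl 3-methylbutanoate | CC(C)CC(=O)OC[C@@](O)(c1ccc(C=O)cc1OC(=O)CC(C)C)/C=C/C | intermediate
13 | secondary ozonide (5-methyl-1,2,4-trioxolan-3-yl in place of propenyl; ring carbons unassigned) | CC(C)CC(=O)OC[C@@](O)(c1ccc(C=O)cc1OC(=O)CC(C)C)C1OOC(C)O1 | intermediate (not isolated)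
14 | (2S)-2-[4-formyl-2-(3-methylbutanoyloxy)phenyl]-2-hydroxy-3-oxopropyl 3-methylbutanoate | CC(C)CC(=O)OC[C@@](O)(c1ccc(C=O)cc1OC(=O)CC(C)C)C=O | intermediate (not isolated)
15 | (2R)-2-[4-formyl-2-(3-methylbutanoyloxy)phenyl]-2,3-dihydroxypropyl 3-methylbutanoate | CC(C)CC(=O)OC[C@@](O)(c1ccc(C=O)cc1OC(=O)CC(C)C)CO | intermediate
16 | [(2R)-2-[4-formyl-2-(3-methylbutanoyloxy)phenyl]oxiran-2-yl]methyl 3-methylbutanoate | CC(C)CC(=O)OC[C@@]1(c2ccc(C=O)cc2OC(=O)CC(C)C)CO1 | target

**Totals**
Total step count: 7. Longest linear sequence: 6 (steps 1, 3, 4, 5, 6, 7, from 1).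

**Steps most likely to fail**

Step 3 (hydroarylation). The two alkyne ends differ only as CH2OH against CH(OH)CH3, so a regioisomer and ArI reduction can cost yield. They cannot cost ee.
Fallback: build the same alkene from an allene instead of the alkyne.
- It sets out from 1. Crabbé homologation ((CH2O)n, i-Pr2NH, CuBr, dioxane, reflux) passes through the Mannich base (R)-5-[di(propan-2-yl)amino]pent-3-yn-2-ol F1 and gives (R)-penta-3,4-dien-2-ol F2.
- A Pd(PPh3)4-catalysed three-component coupling of F2 with 6 and sodium 3-methylbutanoate (DMF, 50 °C) follows.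
- Carbopalladation puts the aryl group on the central allene carbon, and the carboxylate attacks the CH2 end of the π-allyl complex.
- This comes back to the route at 8, with steps 1, 3 and 4 no longer needed.
- The E/Z ratio is checked by NOE and the minor isomer is removed.

Step 5 (selenation and [2,3] shift). SN2 at the hindered secondary allylic carbon may be slow or leak through ionisation or SN2', and 9 cannot be stored.
Fallback: the sulfur (Mislow-Evans) version, which has isolable intermediates.
- It sets out from 8. PhSSPh/PBu3 (THF, 0 °C) gives, with inversion, the sulfide (2Z,4S)-2-[4-formyl-2-(3-methylbutanoyloxy)phenyl]-4-(phenylsulfanyl)pent-2-en-1-yl 3-methylbutanoate F3, which can be purified and its ee checked.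
- mCPBA (1 equiv, CH2Cl2, -78 °C) gives the sulfoxide (2Z,4S)-2-[4-formyl-2-(3-methylbutanoyloxy)phenyl]-4-(phenylsulfinyl)pent-2-en-1-yl 3-methylbutanoate F4.
- Warming with P(OMe)3 in MeOH (40 °C) drains the [2,3] equilibrium through the sulfenate (2S,3E)-2-[4-formyl-2-(3-methylbutanoyloxy)phenyl]-2-[(phenylsulfanyl)oxy]pent-3-en-1-yl 3-methylbutanoate F5.
- This comes back to the route at 12.

Step 6 (reduction of one aldehyde beside the other). The aromatic CHO may be partly reduced as well.
Fallback: give up the selectivity and restore the aromatic aldehyde by oxidation.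
- It sets out from 14. Zn(BH4)2 (Et2O, -20 °C, non-basic) reduces both aldehydes to the triol (2R)-2,3-dihydroxy-2-[4-(hydroxymethyl)-2-(3-methylbutanoyloxy)phenyl]propyl 3-methylbutanoate F6.
- Activated MnO2 (CH2Cl2, rt) then oxidises only the primary benzylic alcohol.
- This comes back to the route at 15.

**Further compounds**
F1 | step 3 | (R)-5-[di(propan-2-yl)amino]pent-3-yn-2-ol | C[C@@H](O)C#CCN(C(C)C)C(C)C
F2 | step 3 | (R)-penta-3,4-dien-2-ol | C[C@@H](O)C=C=C
F3 | step 5 | (2Z,4S)-2-[4-formyl-2-(3-methylbutanoyloxy)phenyl]-4-(phenylsulfanyl)pent-2-en-1-yl 3-methylbutanoate | C[C@H](Sc1ccccc1)/C=C(\COC(=O)CC(C)C)c1ccc(C=O)cc1OC(=O)CC(C)C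
F4 | step 5 | (2Z,4S)-2-[4-formyl-2-(3-methylbutanoyloxy)phenyl]-4-(phenylsulfinyl)pent-2-en-1-yl 3-methylbutanoate | C[C@H](S(=O)c1ccccc1)/C=C(\COC(=O)CC(C)C)c1ccc(C=O)cc1OC(=O)CC(C)C
F5 | step 5 | (2S,3E)-2-[4-formyl-2-(3-methylbutanoyloxy)phenyl]-2-[(phenylsulfanyl)oxy]pent-3-en-1-yl 3-methylbutanoate | CC(C)CC(=O)OC[C@@](OSc1ccccc1)(c1ccc(C=O)cc1OC(=O)CC(C)C)/C=C/C
F6 | step 6 | (2R)-2,3-dihydroxy-2-[4-(hydroxymethyl)-2-(3-methylbutanoyloxy)phenyl]propyl 3-methylbutanoate | CC(C)CC(=O)OC[C@@](O)(c1ccc(CO)cc1OC(=O)CC(C)C)CO
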